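You ask for a quick number, so I start from amounts: in a fed run I set how much product stands against how much nucleophile has gone in by then, both as fractions of the electrophile charged.

| flask | electrophile | nucleophile | temperature | remark | time |
|---|---|---|---|---|---|
| Monday's | 20 mM | 0.45 equiv (fed, over 20 h) | 0 °C | run made earlier |  |
| Thursday's | 20 mM | 1.7 equiv (fed, over 20 h) | 11 °C | run made earlier |  |
| violet | 20 mM | 0.660 equiv | 5 °C | everything together at the start | 20 h |
| grey | 20 mM | 2.00 equiv (fed, over 20 h) | 5 °C |  | 20 h |

| Monday's: time / h | Monday's: product / % | Thursday's: time / h | Thursday's: product / % |
|---|---|---|---|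
| 1.00 | 0 | 1.00 | 0 |
| 2.00 | 0 | 2.50 | 2.5 |
| 3.00 | 2.0 | 5.00 | 8.6 |
| 5.00 | 2.4 | 8.00 | 19.5 |
| 8.00 | 3.8 | 10.0 | 25.7 |
| 15.0 | 6.7 | 15.0 | 39.9 |

(readings scatter by 1 percentage point)

- the earlier runs were read with a standard deviation of 1 percentage point
- a reading or a percentage of product counts all its forms, free or not

* which one finishes higher in amount of product, in percent of the electrophile charged ("neither" within 2 percentage points) (violet / grey / neither)
* amount of product at the end, in percent of the electrophile charged, violet
* amount of product at the end, in percent of the electrophile charged, grey

I call that ratio the capture share. In Thursday's run it climbs from 0.202 at 5.00 h to the value below, and I hold the last reading of each run as its share for the end of a feed: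

Thursday's run, 11 °C: 0.313

Monday's run, 0 °C: 0.199

Straight between them, at 5 °C: 0.251

This capture share at the temperature of both new flasks, multiplied by the charge, puts grey at 50.1%. Violet, where the nucleophile is the limiting reagent, has its whole charge in at the start, a way of adding that neither run measured. The share as it stands gives violet 16.5%, which I treat as a low figure, but to match grey it needs a share of 0.759, against Thursday's 0.313, so I say grey.

Your forecast also says grey, with 23% for violet and 41% for grey, on the reading that “most of the fed nucleophile does not reach product”. My grey stands higher than yours.

The flasks give grey, with violet at 29.6% and grey at 50.4%.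

    electrophile + product ⇌ idle adduct, settled at all times (K = 110 L mol⁻¹, ΔH = −46.0 kJ mol⁻¹)
    electrophile + nucleophile → acid set free + product (k = 4.20 L mol⁻¹ h⁻¹, Ea = 58.0 kJ mol⁻¹)
    nucleophile + acid set free ⇌ protonated nucleophile, settled at all times (K = 47000 L mol⁻¹, ΔH = −18.0 kJ mol⁻¹)
    (constants at 5 °C)

By capture share, grey holds 0.252 and violet 0.448, so violet turns more of its charge into product than grey does, yet violet finishes lower, and the main reason is the difference in equivalents of nucleophile: with that difference taken away, violet ends at 67.3% instead of 29.6%. The flask like violet but with 1.70 equiv of nucleophile reaches 61.3%, a capture share of 0.361.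

Readings and results were computed for substances that don't exist; the scatter is artificial.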